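**Strategy.** C3 and C4 of the oxolane ring (O1, C2–C5) each bear one oxygenated carbon atom: the hydroxymethyl carbon on C3 and ring atom C5 on C4. Each is also bonded to an (S)-configured aryl carbinol carbon (C2 and the side-chain CHOH). Cutting O1–C5 therefore uncovers a twofold axis. Both extra carbons are drawn from CO. One double carbonylation turns a twofold-symmetric trans-epoxide, flanked by two silylated aryl carbinol carbons, into the trans-succinic anhydride. It forms the C3–CH2OH and C4–C5 bonds, closes one ring and fixes C3 and C4 by two inversions. Reduction, monoprotection and a single Williamson closure of O1–C5 then break the symmetry.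

Key step: step 7

Remark: the SMILES is read as the (2S,3S,4S)-oxolane with an (S)-carbinol, so all three ring substituents are cis. In the Why lines, C2–C5 are the locants of the target ring and Cα is the side-chain carbinol carbon.

Step 1
Reactants: 1 4-(benzyloxy)-3-methoxybenzaldehyde (O-benzylvanillin, 2 equiv); 2 ethynylmagnesium bromide
Product: 4 1,4-bis[4-(benzyloxy)-3-methoxyphenyl]but-2-yne-1,4-diol (dl/meso mixture), via ethynediylbis(magnesium bromide) 3 (not isolated)
Conditions: 2, EtMgBr (1.05 equiv), THF, 0 → 40 °C; then 1 (2 equiv), 0 °C → rt; aq. NH4Cl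
Reagents that add atoms: none
Why: EtMgBr removes the acetylenic proton of 2, and the resulting bis-Grignard reagent adds twice to the non-enolisable aldehyde (Grignard addition); the two unselectively formed stereocentres are erased in step 2.

Step 2
Reactants: 4
Product: 5 1,4-bis[4-(benzyloxy)-3-methoxyphenyl]but-2-yne-1,4-dione
Conditions: activated MnO2 (excess), CH2Cl2, rt
Reagents that add atoms: none
Why: Benzylic-propargylic alcohols are among the fastest substrates of the neutral MnO2 oxidation, which leaves the benzyl ethers and the electrophilic ynedione alone.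

Step 3
Reactants: 5
Product: 6 (1R,4R)-1,4-bis[4-(benzyloxy)-3-methoxyphenyl]but-2-yne-1,4-diol
Conditions: (R)-Alpine-Borane (B-isopinocampheyl-9-BBN from (+)-α-pinene, 2.6 equiv), THF (concentrated), 0 °C → rt; then HOCH2CH2NH2, Et2O
Reagents that add atoms: none
Why: Midland reduction, in which the alkynyl group is the small and the aryl group the large substituent in the cyclic hydride-transfer transition state, so this reagent antipode sets both C2 and Cα as R (ynediol descriptor); it is preferred to Ru–TsDPEN transfer hydrogenation, where aryl and alkynyl compete as the directing π-group, and the twofold reduction enriches the chiral diol at the cost of a separable meso isomer (Horeau amplification).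

Step 4
Reactants: 6
Product: 7 (1S,4S,2E)-1,4-bis[4-(benzyloxy)-3-methoxyphenyl]but-2-ene-1,4-diol
Conditions: NaAlH2(OCH2CH2OMe)2 (3.5 equiv), THF, 0 °C → rt; aq. potassium sodium tartrate
Reagents that add atoms: none
Why: Alkoxide-directed trans-hydroalumination of the propargylic diol followed by protonolysis gives only the E-alkene and leaves the carbinol carbons untouched (R becomes S only because aryl now outranks the sp2 carbon).

Step 5
Reactants: 7
Product: 8 (R,R)-[(2R,3R)-oxirane-2,3-diyl]bis{[4-(benzyloxy)-3-methoxyphenyl]methanol} (trans-epoxide, erythro at both ends)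
Conditions: Ti(Oi-Pr)4 (0.2 equiv), D-(−)-diisopropyl tartrate (0.24 equiv), t-BuOOH (decane), 4 Å MS, CH2Cl2, −20 °C
Reagents that add atoms: tert-butyl hydroperoxide, CC(C)(C)OO
Why: Sharpless asymmetric epoxidation in the matched sense: with D-(−)-tartrate the (S)-aryl allylic carbinol is the fast-reacting antipode, both hydroxyls steer oxygen to the same one of the two diastereotopic alkene faces, and the erythro (anti) relation results at both ends, while traces of the (R,R)-diol are mismatched and stay behind.

Step 6
Reactants: 8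
Product: 9 (2S,3S)-2,3-bis{(R)-[4-(benzyloxy)-3-methoxyphenyl][(tert-butyldimethylsilyl)oxy]methyl}oxirane
Conditions: TBSCl (2.6 equiv), imidazole, DMF, rt
Reagents that add atoms: tert-butyldimethylsilyl chloride, CC(C)(C)[Si](C)(C)Cl
Why: Standard imidazole-promoted silylation under conditions too mild for Payne rearrangement; the silyl ether is a poor Lewis base that should not compete with the epoxide for the aluminium centre in step 7 (oxirane descriptors change from R to S by CIP ranking only).

Step 7
Reactants: 9; 10 carbon monoxide (2 equiv consumed)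
Product: 12 (3R,4R)-3,4-bis{(S)-[4-(benzyloxy)-3-methoxyphenyl][(tert-butyldimethylsilyl)oxy]methyl}oxolane-2,5-dione (trans-anhydride), via cis-β-lactone 11 (not isolated)
Conditions: [(ClTPP)Al(THF)2][Co(CO)4] (ClTPP = meso-tetra(4-chlorophenyl)porphyrinato, 5–10 mol %), CO (60 bar), 1,4-dioxane, 90 °C
Reagents that add atoms: carbon monoxide 10, [C-]#[O+]
Why: Proposed new method: the aluminium cation binds the epoxide oxygen, [Co(CO)4]− opens one of the two equivalent carbons by SN2 from the rear, CO inserts into the C–Co bond with retention and the aluminium alkoxide closes cis-β-lactone 11 on the acylcobalt (4-exo-trig); in a second cycle the cobaltate cleaves the alkyl C–O bond of 11 at the other former epoxide carbon, again by SN2, a second CO inserts and the carboxylate closes the five-membered anhydride ring on the acylcobalt (5-exo-trig). The closest known reaction type is the stereospecific one-pot double carbonylation of simple alkyl-substituted 1,2-disubstituted epoxides to succinic anhydrides with this ion-pair catalyst (trans-epoxide to trans-anhydride), which has not been shown for an epoxide flanked by two branched, oxygen-bearing carbons. Both new stereocentres (C3 and C4) are fixed solely by the two inversions, so (2S,3S)-9 must give (3R,4R)-12, which has the anti aldol-type relation at both ends that the all-cis target needs, while C2 and Cα are spectators (R becomes S by ranking only). No regioselectivity is required, because the twofold axis makes the two epoxide carbons identical and both are carbonylated in any case. The selectivity that is required is SN2 opening in preference to a Lewis-acid-induced 1,2-shift of aryl or hydride (semipinacol or Meinwald type) and to benzylic ionisation; it is served by the non-chelating silyl ethers, by the inductive deactivation of both epoxide carbons towards cationic pathways, by the pairing of a mild Lewis acid with a strong nucleophile and by high CO pressure. Shielding of the rear side by the silyloxybenzyl groups is the main risk and is met with higher catalyst loading and longer reaction time.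

Step 8
Reactants: 12
Product: 13 (2S,3S)-2,3-bis{(S)-[4-(benzyloxy)-3-methoxyphenyl][(tert-butyldimethylsilyl)oxy]methyl}butane-1,4-diol
Conditions: LiAlH4, THF, 0 °C → rt (12 added to the hydride)
Reagents that add atoms: none
Why: LiAlH4 reduction of a cyclic anhydride runs through the γ-lactone to the 1,4-diol faster than any enolisation, so C3 and C4 are not epimerised, silyl and benzyl ethers are inert, and afterwards no stereocentre is α to a carbonyl group.

Step 9
Reactants: 13
Product: 14 (2S,3S)-2,3-bis{(S)-[4-(benzyloxy)-3-methoxyphenyl][(tert-butyldimethylsilyl)oxy]methyl}-4-(naphthalen-2-ylmethoxy)butan-1-ol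
Conditions: Ag2O (1.5 equiv), 2-(bromomethyl)naphthalene (1.1 equiv), CH2Cl2, rt
Reagents that add atoms: 2-(bromomethyl)naphthalene, BrCc1ccc2ccccc2c1
Why: Ag2O-mediated Williamson-type monoalkylation of a symmetric diol, in which the internally hydrogen-bonded diol reacts faster than its monoether; the hydroxyls are homotopic so only one monoether exists, the neutral medium avoids silyl migration, and the naphthylmethyl group is chosen because it is hydrogenolysed faster than an alkyl benzyl ether.

Step 10
Reactants: 14
Product: 15 (2S,3S)-2,3-bis{(S)-[4-(benzyloxy)-3-methoxyphenyl][(tert-butyldimethylsilyl)oxy]methyl}-4-(naphthalen-2-ylmethoxy)butyl methanesulfonate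
Conditions: MsCl, Et3N, CH2Cl2, −20 → 0 °C
Reagents that add atoms: methanesulfonyl chloride, CS(=O)(=O)Cl
Why: Routine mesylation of the only free (primary) hydroxyl; no internal nucleophile is available while both benzylic oxygens are silylated and the other primary oxygen is etherified.

Step 11
Reactants: 15
Product: 17 (S)-[4-(benzyloxy)-3-methoxyphenyl]{(3S,4S,5S)-5-[4-(benzyloxy)-3-methoxyphenyl]-4-[(naphthalen-2-ylmethoxy)methyl]oxolan-3-yl}methanol (all-cis), via desilylated diol mesylate 16 (not isolated)
Conditions: Bu4NF (2.5 equiv), THF, 0 °C → rt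
Reagents that add atoms: none
Why: Fluoride desilylation followed by intramolecular Williamson etherification (5-exo-tet), in which the benzylic oxygen is the nucleophile so the C2–O bond is never broken and the all-cis array is kept; the other alkoxide could only form an oxetane (4-exo-tet), and no carbonyl group is present to allow retro-aldol or elimination.

Step 12
Reactants: 17
Product: 18 4-{(S)-hydroxy[(3S,4S,5S)-5-(4-hydroxy-3-methoxyphenyl)-4-(hydroxymethyl)oxolan-3-yl]methyl}-2-methoxyphenol (target)
Conditions: H2 (1 atm), 10% Pd/C, EtOAc, rt, stopped after uptake of 3 equiv H2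
Reagents that add atoms: none
Why: Catalytic hydrogenolysis: aryl benzyl ethers and the naphthylmethyl ether are the most rapidly cleaved benzyl-type C–O bonds on Pd/C, so in a neutral aprotic solvent the hindered C2–O1 and Cα–OH bonds should survive, and no stereocentre is touched.

**Compound list**
1 | 4-(benzyloxy)-3-methoxybenzaldehyde | O=Cc1ccc(OCc2ccccc2)c(OC)c1 | starting material
2 | ethynylmagnesium bromide | C#C[Mg]Br | starting material
3 | ethynediylbis(magnesium bromide) | Br[Mg]C#C[Mg]Br | intermediate
4 | 1,4-bis[4-(benzyloxy)-3-methoxyphenyl]but-2-yne-1,4-diol, dl/meso mixture | OC(C#CC(O)c1ccc(OCc2ccccc2)c(OC)c1)c1ccc(OCc2ccccc2)c(OC)c1 | intermediate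
5 | 1,4-bis[4-(benzyloxy)-3-methoxyphenyl]but-2-yne-1,4-dione | O=C(C#CC(=O)c1ccc(OCc2ccccc2)c(OC)c1)c1ccc(OCc2ccccc2)c(OC)c1 | intermediate
6 | (1R,4R)-ynediol | O[C@H](c1ccc(OCc2ccccc2)c(OC)c1)C#C[C@H](O)c1ccc(OCc2ccccc2)c(OC)c1 | intermediate
7 | (1S,4S,2E)-enediol | O[C@H](c1ccc(OCc2ccccc2)c(OC)c1)/C=C/[C@H](O)c1ccc(OCc2ccccc2)c(OC)c1 | intermediate
8 | (2R,3R)-trans-epoxy diol, carbinols R, erythro at both ends | O[C@H](c1ccc(OCc2ccccc2)c(OC)c1)[C@H]1O[C@@H]1[C@H](O)c1ccc(OCc2ccccc2)c(OC)c1 | intermediate
9 | (2S,3S)-trans-2,3-bis[(R)-aryl(TBSO)methyl]oxirane | CC(C)(C)[Si](C)(C)O[C@H](c1ccc(OCc2ccccc2)c(OC)c1)[C@H]1O[C@@H]1[C@H](O[Si](C)(C)C(C)(C)C)c1ccc(OCc2ccccc2)c(OC)c1 | intermediate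
10 | carbon monoxide | [C-]#[O+] | starting material
11 | (3R,4S)-cis-3-[(S)-aryl(TBSO)methyl]-4-[(R)-aryl(TBSO)methyl]oxetan-2-one | O=C1O[C@H]([C@H](O[Si](C)(C)C(C)(C)C)c2ccc(OCc3ccccc3)c(OC)c2)[C@@H]1[C@H](O[Si](C)(C)C(C)(C)C)c2ccc(OCc3ccccc3)c(OC)c2 | intermediate
12 | (3R,4R)-trans-3,4-bis[(S)-aryl(TBSO)methyl]oxolane-2,5-dione | O=C1OC(=O)[C@@H]([C@H](O[Si](C)(C)C(C)(C)C)c2ccc(OCc3ccccc3)c(OC)c2)[C@@H]1[C@H](O[Si](C)(C)C(C)(C)C)c2ccc(OCc3ccccc3)c(OC)c2 | intermediate
13 | (2S,3S)-2,3-bis[(S)-aryl(TBSO)methyl]butane-1,4-diol | OC[C@@H]([C@H](O[Si](C)(C)C(C)(C)C)c1ccc(OCc2ccccc2)c(OC)c1)[C@@H](CO)[C@H](O[Si](C)(C)C(C)(C)C)c1ccc(OCc2ccccc2)c(OC)c1 | intermediate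
14 | mono(naphthalen-2-ylmethyl) ether of 13 | OC[C@@H]([C@H](O[Si](C)(C)C(C)(C)C)c1ccc(OCc2ccccc2)c(OC)c1)[C@@H](COCc1ccc2ccccc2c1)[C@H](O[Si](C)(C)C(C)(C)C)c1ccc(OCc2ccccc2)c(OC)c1 | intermediate
15 | methanesulfonate of 14 | CS(=O)(=O)OC[C@@H]([C@H](O[Si](C)(C)C(C)(C)C)c1ccc(OCc2ccccc2)c(OC)c1)[C@@H](COCc1ccc2ccccc2c1)[C@H](O[Si](C)(C)C(C)(C)C)c1ccc(OCc2ccccc2)c(OC)c1 | intermediate
16 | desilylated diol mesylate | CS(=O)(=O)OC[C@@H]([C@H](O)c1ccc(OCc2ccccc2)c(OC)c1)[C@@H](COCc1ccc2ccccc2c1)[C@H](O)c1ccc(OCc2ccccc2)c(OC)c1 | intermediate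
17 | all-cis oxolane, two phenolic benzyl ethers and one naphthylmethyl ether | COc1cc([C@@H](O)[C@@H]2CO[C@H](c3ccc(OCc4ccccc4)c(OC)c3)[C@@H]2COCc2ccc3ccccc3c2)ccc1OCc1ccccc1 | intermediate
18 | CNP0236765.9 | COc1cc([C@@H](O)[C@@H]2CO[C@H](c3ccc(O)c(OC)c3)[C@@H]2CO)ccc1O | target

**Total steps:** 12. **Longest linear sequence:** 12 (fully linear; 1 enters twice in step 1).

**Steps most likely to fail**

Step 7. The cobaltate may fail to reach the rear side of the hindered epoxide carbons. Turnover would then stop, or a Lewis-acid-induced 1,2-shift of aryl or hydride would outrun ring opening. The fallback uses known chemistry, leaves from 6 and returns at 13, and takes the two carbons from ethylene instead of CO.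
- Silylation of 6 (TBSCl, imidazole, DMF) gives the bis(silyl ether) of the ynediol F1.
- Ene–yne cross-metathesis with ethylene (second-generation Grubbs catalyst RuCl2(=CHPh)(H2IMes)(PCy3), toluene, 80 °C), a reaction favoured by propargylic oxygen substituents, gives the 2,3-disubstituted buta-1,3-diene F2.
- Twofold hydroboration with 9-BBN-H places boron on both CH2 termini. It sets C3 and C4 through the anti 1,2-induction known for 1,1-disubstituted allylic ethers and gives the bis(9-BBN) adduct F3.
- Oxidation with NaBO3 or H2O2/NaOH gives 13.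

Stereocontrol is then substrate-based and not stereospecific, so minor diastereomers would have to be removed at 13.

Step 3. Hydride transfer to the electron-rich aryl ketones may be slow. The reagent could then dissociate into 9-BBN-H and pinene and reduce unselectively, or nucleophiles could add to the activated triple bond. The fallback leaves from 4 and returns at 8. It drops the oxidation–reduction pair and lets the epoxidation do the resolution.
- 4 is reduced directly with NaAlH2(OCH2CH2OMe)2 to the stereoisomeric mixture of (E)-enediols F4.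
- Sharpless kinetic resolution (Ti(Oi-Pr)4, D-(−)-diisopropyl tartrate, substoichiometric t-BuOOH, −20 °C) epoxidises only alkenes next to an (S)-carbinol.
- The (S,S)-diol gives 8 and the (R,R)-diol is left unchanged.
- The meso diol gives the erythro/threo epoxy diol F5, which is removed by chromatography.

At most a quarter of the material can end up in 8, but the route becomes two steps shorter.

Step 9. The flanking silyloxybenzyl groups may make alkylation sluggish, or the first and second alkylation may be poorly discriminated. The fallback leaves from 13 and returns at 14, and breaks the symmetry through a ring instead of by relative rates.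
- 13 and 2-naphthaldehyde dimethyl acetal (PPTS, CH2Cl2, molecular sieves) give the seven-membered naphthylidene acetal F6.
- The two acetal C–O bonds of F6 are equivalent, so reductive opening with i-Bu2AlH (CH2Cl2, 0 °C) can give only 14.

**Further compounds**
F1 | step 7 | (1R,4R)-ynediol bis(tert-butyldimethylsilyl ether) | CC(C)(C)[Si](C)(C)O[C@H](c1ccc(OCc2ccccc2)c(OC)c1)C#C[C@H](O[Si](C)(C)C(C)(C)C)c1ccc(OCc2ccccc2)c(OC)c1
F2 | step 7 | 2,3-bis[(R)-aryl(TBSO)methyl]buta-1,3-diene | C=C([C@H](O[Si](C)(C)C(C)(C)C)c1ccc(OCc2ccccc2)c(OC)c1)C(=C)[C@H](O[Si](C)(C)C(C)(C)C)c1ccc(OCc2ccccc2)c(OC)c1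
F3 | step 7 | 1,4-bis(9-borabicyclo[3.3.1]nonan-9-yl) adduct with the configuration of 13 | B1(C[C@@H]([C@H](O[Si](C)(C)C(C)(C)C)c2ccc(OCc3ccccc3)c(OC)c2)[C@@H](CB2C3CCCC2CCC3)[C@H](O[Si](C)(C)C(C)(C)C)c2ccc(OCc3ccccc3)c(OC)c2)C2CCCC1CCC2
F4 | step 3 | (E)-1,4-bis[4-(benzyloxy)-3-methoxyphenyl]but-2-ene-1,4-diol, dl/meso mixture | OC(/C=C/C(O)c1ccc(OCc2ccccc2)c(OC)c1)c1ccc(OCc2ccccc2)c(OC)c1
F5 | step 3 | epoxy diol from the meso diol (erythro at one end, threo at the other) | O[C@H](c1ccc(OCc2ccccc2)c(OC)c1)[C@H]1O[C@@H]1[C@@H](O)c1ccc(OCc2ccccc2)c(OC)c1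
F6 | step 9 | trans-5,6-disubstituted 2-(naphthalen-2-yl)-1,3-dioxepane from 13 | C1(c2ccc3ccccc3c2)OC[C@@H]([C@H](O[Si](C)(C)C(C)(C)C)c2ccc(OCc3ccccc3)c(OC)c2)[C@H]([C@H](O[Si](C)(C)C(C)(C)C)c2ccc(OCc3ccccc3)c(OC)c2)CO1
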